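**Retrosynthetic overview**
1. Paratocarpin G ⇒ Claisen–Schmidt disconnection of the enone C=C (last step, no protecting groups) into a ring-A methyl ketone and a dihydrobenzofuranol aldehyde.
2. Aldehyde ⇒ aryl C–O bond (intramolecular SNAr) and benzylic C–O bond (water, inversion), back to a trans-epoxy tertiary carbinol with an ortho C–F bond and an acetal-masked para-CHO; the epoxide oxygen becomes the ring oxygen.
3. Epoxide ⇒ Shi epoxidation of an E-alkene ⇒ Heck coupling of a bromofluoroaryl acetal with 2-methylbut-3-en-2-ol.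
4. Ring-A ketone ⇒ C-prenylation of resacetophenone.
5. Ring order: both benzene rings are bought; the dihydrofuran ring (ring C) is the only ring made, in step 3.

Assumption: 2-(3-bromo-4-fluorophenyl)-1,3-dioxolane (compound 1, the ethylene acetal of 3-bromo-4-fluorobenzaldehyde) is bought as such.

**Step 1**
Reactants: 1 aryl bromide acetal [2-(3-bromo-4-fluorophenyl)-1,3-dioxolane]; 2 alkenol [2-methylbut-3-en-2-ol]
Product: 3 (3E)-4-[5-(1,3-dioxolan-2-yl)-2-fluorophenyl]-2-methylbut-3-en-2-ol
Conditions: Pd(OAc)2 (2 mol%), P(o-tol)3 (4 mol%), K2CO3, Bu4NBr, DMF, 90 °C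
Reagents that add atoms: none
Why: Mizoroki–Heck reaction, in which zerovalent palladium inserts into the C–Br bond (C–F is inert), syn-carbopalladation of the terminal alkene and syn β-hydride elimination (only benzylic hydrogens are available) give the E-alkene, while the acetal and the tertiary alcohol survive the basic medium.

**Step 2**
Reactants: 3 (3E)-4-[5-(1,3-dioxolan-2-yl)-2-fluorophenyl]-2-methylbut-3-en-2-ol
Product: 4 2-[(2R,3S)-3-[5-(1,3-dioxolan-2-yl)-2-fluorophenyl]oxiran-2-yl]propan-2-ol
Conditions: 1,2:4,5-di-O-isopropylidene-β-L-erythro-2,3-hexodiulo-2,6-pyranose (C12H18O6, 30 mol%), KHSO5 (as 2KHSO5·KHSO4·K2SO4), K2CO3, Bu4NHSO4, MeCN/CH2(OMe)2/aq. Na2B4O7–Na2EDTA buffer (pH 10.5), 0 °C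
Reagents that add atoms: potassium peroxymonosulfate (KHSO5), SMILES [K+].[O-]S(=O)(=O)OO
Why: Shi asymmetric epoxidation, in which the chiral dioxirane formed from the ketone transfers oxygen stereospecifically (syn) through a spiro transition state to one face of the E-alkene and so sets both epoxide stereocentres; the L-series ketone is used because the D-fructose-derived ketone attacks the opposite face (it gives (R,R)-trans-β-methylstyrene oxide), and the pH 10.5 medium leaves the acetal and the unactivated C–F bond untouched.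

**Step 3**
Reactants: 4 2-[(2R,3S)-3-[5-(1,3-dioxolan-2-yl)-2-fluorophenyl]oxiran-2-yl]propan-2-ol
Product: 6 (2R,3R)-3-hydroxy-2-(2-hydroxypropan-2-yl)-2,3-dihydro-1-benzofuran-5-carbaldehyde, via triol aldehyde 5 (not isolated)
Conditions: H2SO4 (0.5 M aq.), THF, 40 °C; then K2CO3 (excess), DMSO, THF/H2O distilled off, 80 °C (0.05 M)
Reagents that add atoms: water, SMILES O
Why: Proposed new method: an acid-then-base, one-flask relay in which the epoxide oxygen becomes the ring oxygen — dilute acid hydrolyses the dioxolane (switching the arene from SNAr-inert to para-formyl-activated) and opens the protonated trans-epoxide by backside attack of water at the benzylic carbon only (the other epoxide carbon is neopentyl-like and inductively deactivated, and the electron-poor aryl disfavours a free benzylic cation), so C3 is set by inversion while the former epoxide oxygen stays on C2 with retention; after the pH switch that oxygen, the most acidic and least hindered alkoxide of triol 5 (the benzylic oxygen could only close a four-membered ring and the tertiary one a slower six-membered ring), adds to the C–F carbon and expels fluoride through a Meisenheimer adduct (5-exo), giving the trans-(2R,3R) ring C; the closest known reaction types are acid-catalysed anti-hydrolysis of aryl epoxides and intramolecular SNAr etherification of 2-(2-fluoroaryl)ethanols, which have not been merged on a 2,3-epoxy tertiary carbinol with a latent activating group.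

**Step 4**
Reactants: 7 resacetophenone [1-(2,4-dihydroxyphenyl)ethan-1-one]; 8 prenyl bromide [1-bromo-3-methylbut-2-ene]
Product: 9 1-[2,4-dihydroxy-3-(3-methylbut-2-en-1-yl)phenyl]ethan-1-one
Conditions: KOH (10% aq., 2 equiv), 0 °C to rt
Reagents that add atoms: none
Why: Nuclear (C-)prenylation of a phenoxide, in which the resorcinol dianion in water (oxygens shielded by hydrogen bonding) is alkylated at C3, the carbon flanked by both phenoxide oxygens; the yield is modest (about 25–35%) and the 5-prenyl and O-prenyl isomers are removed by chromatography.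

**Step 5**
Reactants: 9 1-[2,4-dihydroxy-3-(3-methylbut-2-en-1-yl)phenyl]ethan-1-one (1.5 equiv); 6 (2R,3R)-3-hydroxy-2-(2-hydroxypropan-2-yl)-2,3-dihydro-1-benzofuran-5-carbaldehyde
Product: 11 Paratocarpin G, via aldol adduct 10 (not isolated)
Conditions: KOH (50% aq.), EtOH, 0 °C to rt, 36 h; then AcOH to pH 6 at 0 °C
Reagents that add atoms: none
Why: Claisen–Schmidt condensation, in which the ketone enolate adds to the non-enolisable aldehyde and E1cB dehydration gives the thermodynamically favoured E-enone; aqueous KOH tolerates the free hydroxyl groups, and C2 and C3 of ring C carry no acidifying group and are not epimerised.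

**Compound list**
1 | 2-(3-bromo-4-fluorophenyl)-1,3-dioxolane | Fc1ccc(C2OCCO2)cc1Br | starting material
2 | 2-methylbut-3-en-2-ol | C=CC(C)(C)O | starting material
3 | (3E)-4-[5-(1,3-dioxolan-2-yl)-2-fluorophenyl]-2-methylbut-3-en-2-ol | CC(C)(O)/C=C/c1cc(C2OCCO2)ccc1F | intermediate
4 | 2-[(2R,3S)-3-[5-(1,3-dioxolan-2-yl)-2-fluorophenyl]oxiran-2-yl]propan-2-ol | CC(C)(O)[C@@H]1O[C@H]1c2cc(C3OCCO3)ccc2F | intermediate
5 | 4-fluoro-3-[(1R,2R)-1,2,3-trihydroxy-3-methylbutyl]benzaldehyde | O=Cc1ccc(F)c(c1)[C@@H](O)[C@H](C(C)(C)O)O | intermediate (not isolated)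
6 | (2R,3R)-3-hydroxy-2-(2-hydroxypropan-2-yl)-2,3-dihydro-1-benzofuran-5-carbaldehyde | O=Cc1ccc2c(c1)[C@@H](O)[C@H](C(C)(C)O)O2 | intermediate
7 | 1-(2,4-dihydroxyphenyl)ethan-1-one | CC(=O)c1ccc(O)cc1O | starting material
8 | 1-bromo-3-methylbut-2-ene | CC(C)=CCBr | starting material
9 | 1-[2,4-dihydroxy-3-(3-methylbut-2-en-1-yl)phenyl]ethan-1-one | CC(=O)c1ccc(O)c(CC=C(C)C)c1O | intermediate
10 | 1-[2,4-dihydroxy-3-(3-methylbut-2-en-1-yl)phenyl]-3-hydroxy-3-[(2R,3R)-3-hydroxy-2-(2-hydroxypropan-2-yl)-2,3-dihydro-1-benzofuran-5-yl]propan-1-one (both epimers at the new carbinol carbon) | CC(C)=CCc1c(O)ccc(C(=O)CC(O)c2ccc3c(c2)[C@@H](O)[C@H](C(C)(C)O)O3)c1O | intermediate (not isolated)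
11 | Paratocarpin G, (2E)-1-[2,4-dihydroxy-3-(3-methylbut-2-en-1-yl)phenyl]-3-[(2R,3R)-3-hydroxy-2-(2-hydroxypropan-2-yl)-2,3-dihydro-1-benzofuran-5-yl]prop-2-en-1-one | CC(C)=CCc1c(O)ccc(C(=O)/C=C/c2ccc3c(c2)[C@@H](O)[C@H](C(C)(C)O)O3)c1O | target

**Step count**
Total steps: 5. Longest linear sequence: 4 (steps 1, 2, 3 and 5).

**Three steps most likely to fail**

Step 3 (the proposed new relay). It can fail in three ways:
- Stereochemical leakage: partial cationic opening or water attack at the non-benzylic epoxide carbon would erode dr or ee.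
- Wrong ring size: the tertiary alkoxide of 5 could close the six-membered chroman instead of ring C; this is the least predictable point of the route.
- Hydroxide could displace fluoride intermolecularly.

The fallback uses known chemistry and sets out from epoxide 4. Opening with benzoic acid mediated by Ti(OiPr)4 (CH2Cl2, rt) is the established chelation-controlled, invertive opening of 2,3-epoxy alcohols at the carbon remote from the carbinol. It gives (1R,2R)-1-[5-(1,3-dioxolan-2-yl)-2-fluorophenyl]-2,3-dihydroxy-3-methylbutyl benzoate F1. K2CO3 in MeOH removes the benzoate and gives (1R,2R)-1-[5-(1,3-dioxolan-2-yl)-2-fluorophenyl]-3-methylbutane-1,2,3-triol F2, which is purified and checked for diastereomeric purity. Aqueous acid then frees the aldehyde to give triol 5, now isolated. A separate conventional SNAr cyclisation (K2CO3, DMSO, 80 °C) brings the fallback back to the route at compound 6. This fallback secures the C3 stereochemistry but keeps the same SNAr closure, so it does not remove the ring-size risk.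

Step 5 (unprotected Claisen–Schmidt). The 4-phenoxide deactivates the ketone, so the condensation may be slow and let Cannizzaro loss of 6 compete. Prolonged strong base could also let the tertiary alkoxide attack the para-acyl aryl ether carbon (O-to-O aryl migration to a chroman).

The fallback sets out from ketone 9. 3,4-Dihydro-2H-pyran with pyridinium p-toluenesulfonate (CH2Cl2, rt) protects the non-chelated 4-OH and gives 1-[2-hydroxy-3-(3-methylbut-2-en-1-yl)-4-(oxan-2-yloxy)phenyl]ethan-1-one F3. Condensation with 6 (KOH, EtOH, rt) runs through the protected aldol adduct F4 to the 4-O-tetrahydropyranyl chalcone F5. Pyridinium p-toluenesulfonate in MeOH at 40 °C removes the acetal, and the fallback comes back at compound 11.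

Step 4 (C-prenylation). Yield and C3/C5/O selectivity are poor.

The fallback sets out from resacetophenone 7. O-Alkylation of the free 4-OH with 3-chloro-3-methylbut-1-yne (K2CO3, KI, CuI cat., acetone, reflux) gives 1-{2-hydroxy-4-[(2-methylbut-3-yn-2-yl)oxy]phenyl}ethan-1-one F6. Semi-hydrogenation (H2, Pd/CaCO3 poisoned with Pb(OAc)2, quinoline, EtOAc) gives 1-{2-hydroxy-4-[(2-methylbut-3-en-2-yl)oxy]phenyl}ethan-1-one F7. Aromatic Claisen rearrangement (N,N-diethylaniline, 130 °C) moves the group to C3 with allylic transposition, and the fallback comes back at compound 9.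

**Further compounds**
F1 | step 3 | (1R,2R)-1-[5-(1,3-dioxolan-2-yl)-2-fluorophenyl]-2,3-dihydroxy-3-methylbutyl benzoate | Fc1ccc(C2OCCO2)cc1[C@@H](OC(=O)c3ccccc3)[C@H](C(C)(C)O)O
F2 | step 3 | (1R,2R)-1-[5-(1,3-dioxolan-2-yl)-2-fluorophenyl]-3-methylbutane-1,2,3-triol | Fc1ccc(C2OCCO2)cc1[C@@H](O)[C@H](C(C)(C)O)O
F3 | step 5 | 1-[2-hydroxy-3-(3-methylbut-2-en-1-yl)-4-(oxan-2-yloxy)phenyl]ethan-1-one (racemic at the acetal carbon) | CC(=O)c1ccc(OC2CCCCO2)c(CC=C(C)C)c1O
F4 | step 5 | 3-hydroxy-1-[2-hydroxy-3-(3-methylbut-2-en-1-yl)-4-(oxan-2-yloxy)phenyl]-3-[(2R,3R)-3-hydroxy-2-(2-hydroxypropan-2-yl)-2,3-dihydro-1-benzofuran-5-yl]propan-1-one (epimer mixture, not isolated) | CC(C)=CCc1c(OC2CCCCO2)ccc(C(=O)CC(O)c3ccc4c(c3)[C@@H](O)[C@H](C(C)(C)O)O4)c1O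
F5 | step 5 | (2E)-1-[2-hydroxy-3-(3-methylbut-2-en-1-yl)-4-(oxan-2-yloxy)phenyl]-3-[(2R,3R)-3-hydroxy-2-(2-hydroxypropan-2-yl)-2,3-dihydro-1-benzofuran-5-yl]prop-2-en-1-one | CC(C)=CCc1c(OC2CCCCO2)ccc(C(=O)/C=C/c3ccc4c(c3)[C@@H](O)[C@H](C(C)(C)O)O4)c1O
F6 | step 4 | 1-{2-hydroxy-4-[(2-methylbut-3-yn-2-yl)oxy]phenyl}ethan-1-one | CC(=O)c1ccc(OC(C)(C)C#C)cc1O
F7 | step 4 | 1-{2-hydroxy-4-[(2-methylbut-3-en-2-yl)oxy]phenyl}ethan-1-one | CC(=O)c1ccc(OC(C)(C)C=C)cc1O
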